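Thursday's run took the substrate from 94.9 % at 0.250 min to 41.7 % at 3.00 min. The new flask repeats that recipe, weaker and for longer.

| flask | substrate | activator | remark | time |
|---|---|---|---|---|
| Thursday's | 1.4 M | 1.5 equiv | run made earlier |  |
| flask | 1.0 M | 1.50 equiv |  | 4.0 min |

Thursday's run (percent of the substrate charged)

| time / min | isomer of the product / % | activated form / % | ring / % | open dimer / % | substrate / % |
|---|---|---|---|---|---|
| 0.250 | 1.0 | 3.4 | 0.9 | 0 | 94.9 |
| 0.417 | 0.8 | 4.9 | 1.6 | 2.1 | 90.5 |
| 0.667 | 0 | 6.5 | 1.8 | 5.3 | 85.7 |
| 0.833 | 0 | 9.9 | 5.0 | 8.6 | 80.3 |
| 1.33 | 0 | 5.7 | 3.4 | 16.9 | 69.5 |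
| 2.00 | 0.5 | 7.6 | 4.6 | 25.1 | 55.3 |
| 3.00 | 0.1 | 6.0 | 7.4 | 34.8 | 41.7 |

(scatter of a reading: 1 percentage point)

- percent here means substrate units held: one open dimer counts as two
- a reading or a percentage of ring counts all its forms, free or not
- a reading or a percentage of substrate is of its free form alone

- the species in which most of what was charged as substrate, at 4.0 min sits (isomer of the product / substrate / open dimer / activated form / ring)
- the largest share itself, whichever of these holds it, in percent of the substrate charged

Take the main step first: substrate meets activator. With the equivalents held, the share lost per minute grows with the charge, so the clock of such a flask is charge times time, in molar minutes. Thursday's first reading gives 0.150 L mol⁻¹ min⁻¹, and this step alone would leave about 55.0 % in the new flask.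

Now add capture, in which activated form takes a second substrate into open dimer. At 3.00 min on Thursday, dimers outnumber rings 2.35 to one, a selectivity factor that favours capture. Capture also runs on molar minutes, so the whole-run figure is the one to carry: the loss constant, the natural log of the fall in the substrate share divided by molar minutes, 0.208 L mol⁻¹ min⁻¹. It is larger, and the flask's charge times time, 4.00 M·min, lies close to Thursday's 4.20 M·min, so the reckoning here leaves 43.5 %.

Then the rest. Ring seems to close from activated form by itself, on plain minutes. At the lower charge, capture should lose ground to it, which puts the true figure slightly higher. The isomer readings, 1.0 % at 0.250 min and 0.1 % at 3.00 min, lie near the scatter.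

The forecast says substrate at 45 %, a little above this reckoning, noting that “both bimolecular steps slow”.

At 4.0 min the flask holds substrate at 43.9 %, with open dimer at 30.9 %. It also holds idle adduct at 17.1 %, and the free substrate still stays ahead of both.

ring ⇌ isomer of the product (K = 2.60, k = 0.610 min⁻¹); substrate + activator → activated form (k = 0.0870 L mol⁻¹ min⁻¹); substrate + ring ⇌ idle adduct, settled at all times (K = 21.0 L mol⁻¹); substrate + activated form → open dimer (k = 0.920 L mol⁻¹ min⁻¹); activated form → ring (k = 0.400 min⁻¹) The neighbouring flask, charged at 0.25 M and read at the same time, has a charge times time of 1.00 M·min, so the loss constant leaves 81.2 % there. That neighbour gives 82.6 % of free substrate, with open dimer at 5.01 %.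

The earlier runs and the new flask come from a simulation for an exercise.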